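The target is the (R)-terpinen-4-yl ester of 4-hydroxy-3,5-diprenylbenzoic acid. The route rests on a [4+2] assembly of the cyclohexene ring: its oxygen-bearing quaternary carbon (with isopropyl) and its methyl-bearing alkene carbon sit 1,4 to each other, so a vinyl unit can bridge them as ring CH2–CH=. In one flask, the α-hydroxyalkyl radical of acyclic, racemic 5-hydroxy-6-methylheptan-2-one adds to vinyltriphenylphosphonium bromide under a chiral phosphate (C–C bond and stereocentre), and the resulting ylide closes the ring by Wittig reaction with the methyl ketone (C=C bond). The alcohol is then acylated through its imidazole carboxylate with an aryllithium.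

Key step: step 3

Assumption: the sense of induction of the chiral phosphate in step 3 cannot be predicted with certainty, so the phosphate enantiomer that gives the (R)-alcohol is assigned by a test reaction; TRIP phosphate stands for 3,3′-bis(2,4,6-triisopropylphenyl)-1,1′-binaphthyl-2,2′-diyl phosphate.

Step 1
Reactants: 1 2-methylpropanal; 2 2-(2-bromoethyl)-2-methyl-1,3-dioxolane
Product: 4 rac-2-methyl-5-(2-methyl-1,3-dioxolan-2-yl)pentan-3-ol, via Grignard reagent 3 (not isolated)
Conditions: Mg, THF, 25 °C; then 1, −20 to 0 °C; H2O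
Reagents that add atoms: none
Why: The primary alkylmagnesium bromide formed from 2 adds to the aldehyde (Grignard addition) while the dioxolane keeps the ketone masked; the carbinol centre forms as a racemate, which is acceptable because step 3 removes its hydrogen and sets the centre anew.

Step 2
Reactants: 4 rac-2-methyl-5-(2-methyl-1,3-dioxolan-2-yl)pentan-3-ol
Product: 5 rac-5-hydroxy-6-methylheptan-2-one
Conditions: PPTS, acetone/H2O, 50 °C
Reagents that add atoms: water, O
Why: Mild acid-catalysed acetal hydrolysis should release the methyl ketone without dehydrating the secondary alcohol, the γ-hydroxy ketone standing in equilibrium with its cyclic hemiketal.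

Step 3
Reactants: 5 rac-5-hydroxy-6-methylheptan-2-one; 6 ethenyl(triphenyl)phosphonium bromide
Product: 9 (1R)-4-methyl-1-(propan-2-yl)cyclohex-3-en-1-ol, via hydroxy phosphonium salt 7 (not isolated), via oxido ylide 8 (not isolated)
Conditions: Ir[dF(CF3)ppy]2(dtbbpy)PF6 (1 mol %), quinuclidine (10 mol %), tetrabutylammonium TRIP phosphate (20 mol %, whichever enantiomer delivers the (R)-alcohol), PhCF3, blue LEDs, 25 °C; then KN(SiMe3)2, THF, −78 to 25 °C, same flask; H2O
Reagents that add atoms: none
Why: Proposed new method: the chiral phosphate anion hydrogen-bonds the hydroxyl group of 5, which makes the carbinol C–H hydridic enough for abstraction by the quinuclidine radical cation generated by the excited iridium photocatalyst; the tertiary α-hydroxyalkyl radical adds to the CH2 terminus of 6, the α-phosphonio radical is reduced by the reduced photocatalyst and protonated to salt 7, and the amide base then forms the γ-oxido ylide 8, which olefinates the methyl ketone. The closest known reaction types are the hydrogen-bond-assisted photoredox α-C–H alkylation of alcohols with electron-poor alkenes, chiral-phosphate-controlled additions of hydrogen-bonded prochiral radicals to cationic acceptors, and the annulation of vinylphosphonium salts by conjugate addition and intramolecular Wittig reaction. The cyclohexene ring closes by intramolecular Wittig olefination, a 6-exo attack of the ylide carbon on the ketone followed by collapse of the oxaphosphetane. The new quaternary stereocentre is set in the radical addition by the phosphate, which binds the radical through an O–H···O hydrogen bond and holds the vinylphosphonium cation as its ion pair, so that one face of the planar radical is presented to the acceptor and the configuration of racemic 5 is irrelevant. The step needs hydrogen abstraction only at the carbinol C–H and ring closure only onto the methyl ketone: the first is secured by the hydrogen bond, which activates that one C–H bond, and the second by the single carbonyl group placed four atoms from the carbinol carbon.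

Step 4
Reactants: 9 (1R)-4-methyl-1-(propan-2-yl)cyclohex-3-en-1-ol; 10 1,1′-carbonyldiimidazole
Product: 12 (1R)-4-methyl-1-(propan-2-yl)cyclohex-3-en-1-yl 1H-imidazole-1-carboxylate, via sodium alkoxide 11 (not isolated)
Conditions: NaH, THF, 0 to 25 °C; then 10, 0 to 25 °C; H2O
Reagents that add atoms: none
Why: The tertiary sodium alkoxide should displace one imidazole of 10 by nucleophilic acyl substitution (imidazole carboxylate formation, as for tert-butyl imidazole-1-carboxylate) under basic conditions that leave the carbinol stereocentre and the ring alkene untouched.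

Step 5
Reactants: 13 4-iodophenol; 14 1-bromo-3-methylbut-2-ene
Product: 17 4-iodo-2,6-bis(3-methylbut-2-en-1-yl)phenol, via sodium 4-iodophenolate 15 (not isolated), via sodium monoprenyl phenolate 16 (not isolated)
Conditions: NaH (2.2 equiv), 14 (2.2 equiv), toluene, 25 °C
Reagents that add atoms: none
Why: In non-polar toluene the tightly paired sodium phenolate should be alkylated by the primary allylic bromide at the ortho carbons and not at oxygen (ortho-selective C-alkylation of phenolates, SN2), the para position being blocked by iodine, and the second equivalent repeats the process at the other ortho position.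

Step 6
Reactants: 17 4-iodo-2,6-bis(3-methylbut-2-en-1-yl)phenol; 12 (1R)-4-methyl-1-(propan-2-yl)cyclohex-3-en-1-yl 1H-imidazole-1-carboxylate
Product: 19 (1R)-4-methyl-1-(propan-2-yl)cyclohex-3-en-1-yl 4-hydroxy-3,5-bis(3-methylbut-2-en-1-yl)benzoate, via dilithio aryl species 18 (not isolated)
Conditions: n-BuLi (2.1 equiv), THF, −78 °C; then 12, −78 to 0 °C; H2O
Reagents that add atoms: none
Why: Deprotonation and iodine–lithium exchange should give the aryllithium, which displaces imidazolide from the alkoxycarbonylimidazole (acyl substitution by an organolithium, as in tert-butyl ester formation from Boc2O) to give a hindered, phenolate-deactivated ester that resists a second addition, the stereocentre not being involved.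

Compound list
1 | 2-methylpropanal | CC(C)C=O | starting material
2 | 2-(2-bromoethyl)-2-methyl-1,3-dioxolane | CC1(CCBr)OCCO1 | starting material
3 | [2-(2-methyl-1,3-dioxolan-2-yl)ethyl]magnesium bromide | CC1(CC[Mg]Br)OCCO1 | intermediate
4 | rac-2-methyl-5-(2-methyl-1,3-dioxolan-2-yl)pentan-3-ol | CC(C)C(O)CCC1(C)OCCO1 | intermediate
5 | rac-5-hydroxy-6-methylheptan-2-one | CC(C)C(O)CCC(C)=O | intermediate
6 | ethenyl(triphenyl)phosphonium bromide | C=C[P+](c1ccccc1)(c1ccccc1)c1ccccc1.[Br-] | starting material
7 | [(3R)-3-hydroxy-4-methyl-3-(3-oxobutyl)pentyl](triphenyl)phosphonium bromide | O[C@@](CCC(C)=O)(C(C)C)CC[P+](c1ccccc1)(c1ccccc1)c1ccccc1.[Br-] | intermediate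
8 | potassium (3R)-2-methyl-3-(3-oxobutyl)-5-(triphenyl-λ5-phosphanylidene)pentan-3-olate | [K+].[O-][C@@](CCC(C)=O)(C(C)C)CC=P(c1ccccc1)(c1ccccc1)c1ccccc1 | intermediate
9 | (1R)-4-methyl-1-(propan-2-yl)cyclohex-3-en-1-ol, (R)-terpinen-4-ol | O[C@@]1(C(C)C)CC=C(C)CC1 | intermediate
10 | 1,1′-carbonyldiimidazole | O=C(n1ccnc1)n1ccnc1 | starting material
11 | sodium (1R)-4-methyl-1-(propan-2-yl)cyclohex-3-en-1-olate | [Na+].[O-][C@@]1(C(C)C)CC=C(C)CC1 | intermediate
12 | (1R)-4-methyl-1-(propan-2-yl)cyclohex-3-en-1-yl 1H-imidazole-1-carboxylate | O=C(O[C@@]1(C(C)C)CC=C(C)CC1)n1ccnc1 | intermediate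
13 | 4-iodophenol | Oc1ccc(I)cc1 | starting material
14 | 1-bromo-3-methylbut-2-ene | CC(C)=CCBr | starting material
15 | sodium 4-iodophenolate | [Na+].[O-]c1ccc(I)cc1 | intermediate
16 | sodium 4-iodo-2-(3-methylbut-2-en-1-yl)phenolate | [Na+].[O-]c1ccc(I)cc1CC=C(C)C | intermediate
17 | 4-iodo-2,6-bis(3-methylbut-2-en-1-yl)phenol | CC(C)=CCc1cc(I)cc(CC=C(C)C)c1O | intermediate
18 | lithium 4-lithio-2,6-bis(3-methylbut-2-en-1-yl)phenolate | [Li]c1cc(CC=C(C)C)c(O[Li])c(CC=C(C)C)c1 | intermediate
19 | (1R)-4-methyl-1-(propan-2-yl)cyclohex-3-en-1-yl 4-hydroxy-3,5-bis(3-methylbut-2-en-1-yl)benzoate | CC(C)=CCc1cc(C(=O)O[C@@]2(C(C)C)CC=C(C)CC2)cc(CC=C(C)C)c1O | target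

Total step count: 6. Longest linear sequence: 5 steps (steps 1, 2, 3, 4 and 6, from 2-methylpropanal).

Steps most likely to fail

Step 3 (proposed new method, the riskiest step). Loose ion pairing may give poor enantiofacial discrimination in the radical addition. The hydroxyl group, or the hemiketal form of 5, may add through oxygen to the vinylphosphonium salt. The hydroxy phosphonium salt may also rest as a cyclic oxaphospholane and olefinate slowly. The fallback uses known chemistry, sets out from 5 and returns at 9. Wittig methylenation of the ketone of 5 (Ph3P=CH2, THF) should give racemic 2,6-dimethylhept-6-en-3-ol F1. Swern oxidation should give 2,6-dimethylhept-6-en-3-one F2. Catalytic asymmetric allylboration of this ketone (allyldiisopropoxyborane with the enantiomer of 3,3′-dibromo-BINOL that leads to the R carbinol) should give (4R)-7-methyl-4-(propan-2-yl)octa-1,7-dien-4-ol F3. Ring-closing metathesis with the second-generation Grubbs catalyst should then close the trisubstituted cyclohexene and deliver 9.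

Step 6. Iodine–lithium exchange may stay incomplete on the aggregated lithium phenolate, the aryllithium may be quenched by proton transfer from the doubly activated ArCH2 groups, or acylation may occur at the phenolate oxygen. The fallback sets out from 17 and returns at 19.
- Silylation (TBSCl, imidazole, DMF) should give tert-butyl[4-iodo-2,6-bis(3-methylbut-2-en-1-yl)phenoxy]dimethylsilane F4.
- Iodine–lithium exchange (n-BuLi, THF, −78 °C) should give {4-[tert-butyl(dimethyl)silyl]oxy-3,5-bis(3-methylbut-2-en-1-yl)phenyl}lithium F5.
- Carboxylation with CO2 should give 4-{[tert-butyl(dimethyl)silyl]oxy}-3,5-bis(3-methylbut-2-en-1-yl)benzoic acid F6.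
- 1-Chloro-N,N,2-trimethylprop-1-en-1-amine should convert the acid under neutral conditions into 4-{[tert-butyl(dimethyl)silyl]oxy}-3,5-bis(3-methylbut-2-en-1-yl)benzoyl chloride F7.
- Acylation of sodium alkoxide 11 should give (1R)-4-methyl-1-(propan-2-yl)cyclohex-3-en-1-yl 4-{[tert-butyl(dimethyl)silyl]oxy}-3,5-bis(3-methylbut-2-en-1-yl)benzoate F8.
- Bu4NF buffered with acetic acid should remove the silyl group to give 19.

Step 5. Alkylation may occur at oxygen instead of carbon, may stop at the monoprenyl stage or run on to dienones, and the ortho-prenyl phenol may cyclise to a chroman under acidic work-up. The fallback sets out from 13 and returns at 17. O-Alkylation with 14 (K2CO3, acetone) should give 1-iodo-4-[(3-methylbut-2-en-1-yl)oxy]benzene F9. A clay-promoted 1,3-shift (montmorillonite K10, CH2Cl2, 0 °C) should move the prenyl group to the ortho carbon to give 4-iodo-2-(3-methylbut-2-en-1-yl)phenol F10. A second O-alkylation should give 4-iodo-2-(3-methylbut-2-en-1-yl)-1-[(3-methylbut-2-en-1-yl)oxy]benzene F11, and a second clay-promoted shift should give 17.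

Further compounds
F1 | step 3 | rac-2,6-dimethylhept-6-en-3-ol | CC(C)C(O)CCC(C)=C
F2 | step 3 | 2,6-dimethylhept-6-en-3-one | CC(C)C(=O)CCC(C)=C
F3 | step 3 | (4R)-7-methyl-4-(propan-2-yl)octa-1,7-dien-4-ol | O[C@@](CCC(C)=C)(C(C)C)CC=C
F4 | step 6 | tert-butyl[4-iodo-2,6-bis(3-methylbut-2-en-1-yl)phenoxy]dimethylsilane | CC(C)=CCc1cc(I)cc(CC=C(C)C)c1O[Si](C)(C)C(C)(C)C
F5 | step 6 | {4-[tert-butyl(dimethyl)silyl]oxy-3,5-bis(3-methylbut-2-en-1-yl)phenyl}lithium | [Li]c1cc(CC=C(C)C)c(O[Si](C)(C)C(C)(C)C)c(CC=C(C)C)c1
F6 | step 6 | 4-{[tert-butyl(dimethyl)silyl]oxy}-3,5-bis(3-methylbut-2-en-1-yl)benzoic acid | CC(C)=CCc1cc(C(=O)O)cc(CC=C(C)C)c1O[Si](C)(C)C(C)(C)C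
F7 | step 6 | 4-{[tert-butyl(dimethyl)silyl]oxy}-3,5-bis(3-methylbut-2-en-1-yl)benzoyl chloride | CC(C)=CCc1cc(C(Cl)=O)cc(CC=C(C)C)c1O[Si](C)(C)C(C)(C)C
F8 | step 6 | (1R)-4-methyl-1-(propan-2-yl)cyclohex-3-en-1-yl 4-{[tert-butyl(dimethyl)silyl]oxy}-3,5-bis(3-methylbut-2-en-1-yl)benzoate | CC(C)=CCc1cc(C(=O)O[C@@]2(C(C)C)CC=C(C)CC2)cc(CC=C(C)C)c1O[Si](C)(C)C(C)(C)C
F9 | step 5 | 1-iodo-4-[(3-methylbut-2-en-1-yl)oxy]benzene | CC(C)=CCOc1ccc(I)cc1
F10 | step 5 | 4-iodo-2-(3-methylbut-2-en-1-yl)phenol | CC(C)=CCc1cc(I)ccc1O
F11 | step 5 | 4-iodo-2-(3-methylbut-2-en-1-yl)-1-[(3-methylbut-2-en-1-yl)oxy]benzene | CC(C)=CCOc1ccc(I)cc1CC=C(C)C
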